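A ratio of 226 stands between the two capture steps as charged: free catalyst meets substrate at 439 h⁻¹, catalyst intermediate A meets partner at 1.95 h⁻¹.

the same everywhere: precatalyst 0.18 mM; added ligand 0.26 mM
- north-west: substrate 10 mM; partner 7.00 mM (fed, over 20.0 h); time 40 h; all but partner at the start; partner goes in evenly over 20.0 h, the run ends at 40 h
- south-east: substrate 10 mM; partner 7.00 mM; a single well-mixed tank run continuously and read at steady state, 40 h in it on average
- south-west: substrate 10 mM (fed, over 20.0 h); partner 7.00 mM; time 40 h; a stirred flask in which substrate is dosed at a steady rate over 20.0 h without added volume, worked up at 40 h
- south: substrate 10 mM; partner 7.00 mM; time 40 h; a closed flask charged with all of it at once and left for 40 h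

    partner + catalyst intermediate A → catalyst intermediate B (k1 = 278 M⁻¹ h⁻¹)
    precatalyst → free catalyst (k2 = 0.0357 h⁻¹)
    substrate + free catalyst → catalyst intermediate A (k3 = 43900 M⁻¹ h⁻¹)
    free catalyst + added ligand ⇌ idle complex (K4 = 1900 M⁻¹, k4 = 7810 M⁻¹ h⁻¹)
    catalyst intermediate B ⇌ free catalyst + product (K5 = 0.0044 M, k5 = 5.29 h⁻¹)

- the stated concentrations are those of everything mixed, before any reaction; amounts are the same in each set-up
- the feed brings no volume worth counting
- run time (north-west): 40 h

- the set-up with the highest amount of product at the outlet or at the end, in percent of the substrate put in ("none" if the first two lie within 2 percentage points) (north-west / south-east / south-west / south / none)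
- amount of product at the outlet or at the end, in percent of the substrate put in, north-west
- amount of product at the outlet or at the end, in percent of the substrate put in, south-east
- amount of product at the outlet or at the end, in percent of the substrate put in, south-west
- amount of product at the outlet or at the end, in percent of the substrate put in, south

Because capture by substrate is much faster, the working catalyst waits as catalyst intermediate A, the resting state of the round, and the rate is pseudo-first-order in c(partner) and of zero order in c(substrate). The reckoning made here takes south first. With the whole catalyst charge active and c(partner) as charged, the rate is 0.255 mM h⁻¹, yet the true rate begins at nil, for the precatalyst has a half-life of 19 h, so that the mean active share over the run is a factor of 0.468. The second slowing is the fall of c(partner), softened a little because release of product is not instantaneous: the partner step at charge runs at a fraction 0.368 of the release step.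

The activation slowing accumulates in 0.936, the catalyst exposure, meaning the rate constant of the partner step times the active catalyst summed over the time. Substrate does not enter it. The fall of c(partner) stands on the other side of the balance: the logarithmic fall of partner, plus 0.368 times the fraction of partner used, equals this exposure. Solving by repeated substitution, from 39.2% through 49.0% to 47.3% of partner left, gives south 36.9% of product. Dosed substrate arrives at 0.500 mM h⁻¹, faster than that top rate, so south-west is put level with south. North-west and south-east lie beyond this reckoning, but both hold c(partner) below its charge, north-west during its feed and south-east in its steady tank, and are put lower, so the choice here is none.

The forecast gives 33.9% for north-west, 34.7% for south-east, 36.2% for south-west and 36.5% for south, with none as best, holding that “turnover is then limited mainly by the partner step”. Its south value lies 0.40 percentage points below the reckoning made here.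

The simulation gives 33.8% for north-west, 34.6% for south-east, 36.3% for south-west and 36.4% for south, and so none. South holds 48% of its partner at 40.0 h, against 47.3% from the exposure. The neighbour of north-west charged with 40 mM of substrate has the same exposure, so the reckoning keeps the partner use of north-west and divides the percentage by 4.00, which gives 8.44%. That neighbour gives 8.47%, with 51% of its partner left against 51% in north-west.

All constants belong to no real substance; the result is computed.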